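Reading the equivalents of incoming ligand as the ratio standing in the flask is the trap: each exchange spends one incoming ligand and frees one leaving ligand, so the ratio drifts during the run.

in all of them: starting complex 0.052 M
- spring: incoming ligand 0.50 equiv; leaving ligand 1 equiv; run made earlier
- autumn: incoming ligand 13 equiv; leaving ligand 1 equiv; run made earlier
- elm: incoming ligand 0.400 equiv; leaving ligand 1.00 equiv; time 40 min
- cedar: incoming ligand 1.00 equiv; leaving ligand 1.00 equiv; time 40 min
- oak: incoming ligand 3.00 equiv; leaving ligand 1.00 equiv; time 40 min
- alder: incoming ligand 10.0 equiv; leaving ligand 1.00 equiv; time 40 min

- spring (time / min: complex with one exchanged / %, starting complex / %): 3.00: 4, 72; 5.00: 4, 61; 8.00: 5, 51; 12.0: 4, 42; 15.0: 7, 36; 25.0: 8, 27; 40.0: 3, 15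
- autumn (time / min: complex with one exchanged / %, starting complex / %): 3.00: 29, 30; 5.00: 23, 18; 8.00: 16, 9; 12.0: 12, 6; 15.0: 6, 9; 25.0: 5, 5; 40.0: 3, 4

(readings scatter by 2 percentage points)

- amount of complex with one exchanged at the end, in percent of the starting complex charged for elm, cedar, oak, alder, in this order
- the shape of the row from first to last (rises all the way / rises, then falls / falls all the way / hardly changes / falls, then rises)

- the numbers in the tables scatter by 2 percentage points (one standard deviation)
- "hardly changes" means that all values lie within two and a half points (for a concentration: within two and a half percent of the largest)

Over its last two readings the spring run shows complex with one exchanged at 0.262 of the starting complex then standing. Divided by its charged ratio of incoming to leaving ligand, that reads 0.524, with the scatter of the readings. This is the exchange quotient, [complex with one exchanged][leaving ligand]/([starting complex][incoming ligand]), a mass-action quotient.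

A reckoning of my own borrows [starting complex] at the end from the simulated runs. For elm, the spring end value 15% and the charge ratio give 3.14%. For alder, the autumn end value 4% and the charge ratio give 21.0%, above the 3% of complex with one exchanged that the autumn run reads at its end. So the answer goes back in: if each complex has given up two ligands, the ratio becomes 2.67 and alder gives 5.59%. Oak, with one ligand given up and the spring value of [starting complex], gives 7.86%. Over elm, oak and alder this reckoning therefore rises, then falls.

The forecast differs, with 4%, 5%, 5% and 3.5%, and its shape is hardly changes: “All values lie within scatter, so the row barely changes”.

The flasks give 3.60%, 6.80%, 9.80% and 5.38%, and the row rises, then falls.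

    starting complex + incoming ligand ⇌ leaving ligand + complex with one exchanged (K = 0.500, k = 0.0110 /M/s)
    complex with one exchanged + incoming ligand ⇌ leaving ligand + complex with two exchanged (K = 1.40, k = 0.0110 /M/s)
    complex with two exchanged + incoming ligand ⇌ leaving ligand + complex with three exchanged (K = 1.30, k = 0.00350 /M/s)
    2 starting complex → self-condensation product (k = 0.0180 /M/s)

With the contents at 40 min, the quotient returns oak as 9.86% against 9.80%. On alder it gives 5.79% against 5.38%. Alder keeps its complex with one exchanged because leaving ligand turns complex with two exchanged back into it: without that back reaction, alder ends at 0.241% instead of 5.38%.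

The numbers in the tables come from a simulation for an exercise.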